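The plan rests on disconnecting the C4–O bond of the allylic acetate. The C4 acetoxy group and the C5 tertiary hydroxyl sit trans on the cyclopentenone ring, which is what opening of a C4–C5 epoxide at C4 leaves behind. In one operation, acid-assisted attack of acetic acid on the 4,5-epoxycyclopent-2-enone inverts C4, releases the C5 hydroxyl with its configuration intact and puts the acetyl group on the C4 oxygen only. The precursor is the (1R,5S)-6-oxabicyclo[3.1.0]hex-3-en-2-one carrying the (S)-1-silyloxypentadecyl chain on the quaternary epoxide carbon. Its epoxide face is fixed beforehand by a reagent-controlled reduction followed by hydroxyl-directed epoxidation.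

Key step: step 11

Remark on numbering and configuration: C1 is the ketone, C2=C3 the alkene, C4 the acetoxy carbon, C5 the quaternary carbinol and C6 the side-chain carbinol; the target is 4R,5S,6S, with the C4 acetate and the C6 chain on one ring face and the C5 hydroxyl on the other. Inversion at C4 and retention at C5 of the (1R,5S)-epoxide 15 give exactly this arrangement. The C5 descriptor of 17 reads R only because the silyl ether branch outranks the acetate branch.

Remark on design: the epoxide face is not left to the C6 stereocentre in a nucleophilic epoxidation of the enone, whose sense cannot be predicted with confidence. Two extra steps place a ring hydroxyl by catalyst control and let it direct the epoxidation. O6 stays silylated through step 11 so that it can neither take part in the opening nor accept the acetyl group.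

Step 1
Reactants: 1 pentadecanoyl chloride; 2 bis(trimethylsilyl)acetylene
Product: 3 1-(trimethylsilyl)heptadec-1-yn-3-one
Conditions: AlCl3, CH2Cl2, 0 °C
Reagents that add atoms: none
Why: Friedel–Crafts-type acylation of the bis-silylalkyne, in which the acylium ion replaces one C–Si bond and the deactivated ynone does not react a second time.

Step 2
Reactants: 3 1-(trimethylsilyl)heptadec-1-yn-3-one
Product: 4 (3S)-1-(trimethylsilyl)heptadec-1-yn-3-ol
Conditions: Ru[(S,S)-TsDPEN](p-cymene) (1 mol %), iPrOH, rt
Reagents that add atoms: none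
Why: Noyori asymmetric transfer hydrogenation of an alkynyl ketone, in which the ruthenium hydride/amine pair passes hydride and proton to one carbonyl face and the (S,S)-ligand should give the S propargylic carbinol that becomes C6.

Step 3
Reactants: 4 (3S)-1-(trimethylsilyl)heptadec-1-yn-3-ol
Product: 5 (3S)-heptadec-1-yn-3-ol
Conditions: K2CO3 (0.2 equiv), MeOH, rt
Reagents that add atoms: none
Why: Methoxide-mediated protodesilylation of an alkynylsilane, which frees the terminal alkyne needed for regiocontrol in step 5 and does not touch the carbinol.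

Step 4
Reactants: 5 (3S)-heptadec-1-yn-3-ol
Product: 6 tert-butyl{[(3S)-heptadec-1-yn-3-yl]oxy}dimethylsilane
Conditions: TBSCl, imidazole, DMF, rt
Reagents that add atoms: tert-butyldimethylsilyl chloride, CC(C)(C)[Si](C)(C)Cl
Why: Standard imidazole-promoted O-silylation of a secondary alcohol, giving an ether that should survive every step up to the last one and leaves the stereocentre untouched.

Step 5
Reactants: 6 tert-butyl{[(3S)-heptadec-1-yn-3-yl]oxy}dimethylsilane; 7 ethylene
Product: 9 2-[(1S)-1-(tert-butyldimethylsilyloxy)pentadecyl]cyclopent-2-en-1-one, via dicobalt hexacarbonyl alkyne complex 8 (not isolated)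
Conditions: Co2(CO)8 (1.1 equiv), toluene, rt; then ethylene (25 bar), Me3NO·2H2O, toluene/MeOH, 40 °C
Reagents that add atoms: octacarbonyldicobalt (source of the ring carbonyl), O=C=[Co](=C=O)(=C=O)(=C=O)[Co](=C=O)(=C=O)(=C=O)=C=O
Why: Pauson–Khand [2+2+1] cycloaddition of the complexed terminal alkyne, ethylene and carbon monoxide, which places the alkyne substituent next to the new carbonyl, while amine N-oxide promotion keeps the temperature low enough that the propargylic silyl ether and its stereocentre should survive.

Step 6
Reactants: 9 2-[(1S)-1-(tert-butyldimethylsilyloxy)pentadecyl]cyclopent-2-en-1-one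
Product: 10 (1R)-2-[(1S)-1-(tert-butyldimethylsilyloxy)pentadecyl]cyclopent-2-en-1-ol
Conditions: (S)-2-methyl-CBS-oxazaborolidine (0.2 equiv), BH3·SMe2 (0.7 equiv), THF, −30 °C; MeOH quench
Reagents that add atoms: none
Why: Corey–Bakshi–Shibata 1,2-reduction, in which the substituted alkenyl carbon acts as the large group so that the (S)-catalyst should deliver hydride to give the 1R carbinol under catalyst control, placing the directing hydroxyl on the ring face that must later carry the C5 oxygen.

Step 7
Reactants: 10 (1R)-2-[(1S)-1-(tert-butyldimethylsilyloxy)pentadecyl]cyclopent-2-en-1-ol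
Product: 11 (1R,2R,5S)-1-[(1S)-1-(tert-butyldimethylsilyloxy)pentadecyl]-6-oxabicyclo[3.1.0]hexan-2-ol
Conditions: VO(acac)2 (3 mol %), tBuOOH (1.5 equiv, in decane), CH2Cl2, 0 °C to rt
Reagents that add atoms: tert-butyl hydroperoxide, CC(C)(C)OO
Why: Vanadium-catalysed hydroxyl-directed epoxidation of a cyclic allylic alcohol, in which the oxygen is transferred within the vanadium alkoxide–peroxide complex to the alkene face bearing the ring hydroxyl and so sets both epoxide carbons (future C4 and C5) cis to the 1R carbinol.

Step 8
Reactants: 11 (1R,2R,5S)-1-[(1S)-1-(tert-butyldimethylsilyloxy)pentadecyl]-6-oxabicyclo[3.1.0]hexan-2-ol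
Product: 12 (1R,5S)-1-[(1S)-1-(tert-butyldimethylsilyloxy)pentadecyl]-6-oxabicyclo[3.1.0]hexan-2-one
Conditions: Dess–Martin periodinane, pyridine, CH2Cl2, 0 °C to rt
Reagents that add atoms: none
Why: Dess–Martin oxidation of the secondary alcohol to the ketone under buffered conditions that should leave the epoxide and the silyl ether alone, removing the directing stereocentre once it has done its work.

Step 9
Reactants: 12 (1R,5S)-1-[(1S)-1-(tert-butyldimethylsilyloxy)pentadecyl]-6-oxabicyclo[3.1.0]hexan-2-one
Product: 14 tert-butyldimethyl{(1S)-1-[(1R,5S)-2-(trimethylsilyloxy)-6-oxabicyclo[3.1.0]hex-2-en-1-yl]pentadecyloxy}silane, via lithium enolate 13 (not isolated)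
Conditions: LiN(SiMe3)2 (1.2 equiv), THF, −78 °C; then Me3SiCl (1.5 equiv), −78 to 0 °C
Reagents that add atoms: chlorotrimethylsilane, C[Si](C)(C)Cl
Why: Kinetic enolisation followed by O-silylation, which can only go toward the ring CH2 because the other α-carbon is the fully substituted epoxide carbon, giving a single silyl enol ether.

Step 10
Reactants: 14 tert-butyldimethyl{(1S)-1-[(1R,5S)-2-(trimethylsilyloxy)-6-oxabicyclo[3.1.0]hex-2-en-1-yl]pentadecyloxy}silane
Product: 15 (1R,5S)-1-[(1S)-1-(tert-butyldimethylsilyloxy)pentadecyl]-6-oxabicyclo[3.1.0]hex-3-en-2-one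
Conditions: Pd(OAc)2 (1.1 equiv), MeCN, rt
Reagents that add atoms: none
Why: Saegusa–Ito oxidation, in which Pd(OAc)2 converts the silyl enol ether into a palladium enolate that undergoes β-hydride elimination to the C2=C3 enone under near-neutral conditions the epoxide should tolerate.

Step 11
Reactants: 15 (1R,5S)-1-[(1S)-1-(tert-butyldimethylsilyloxy)pentadecyl]-6-oxabicyclo[3.1.0]hex-3-en-2-one; 16 acetic acid
Product: 17 (1R,5R)-5-[(1S)-1-(tert-butyldimethylsilyloxy)pentadecyl]-5-hydroxy-4-oxocyclopent-2-en-1-yl acetate
Conditions: AcOH (20 equiv), BF3·OEt2 (0.2 equiv), CH2Cl2, −20 to 0 °C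
Reagents that add atoms: none
Why: The Lewis acid activates the epoxide oxygen and acetic acid attacks C4 from the face opposite the C4–O bond, so that bond breaks with inversion while the C5–O bond is never touched; this is the acid-promoted trans opening of vinyl epoxides and of 4,5-epoxycyclopent-2-enones by oxygen nucleophiles. No ring is closed: the oxirane is opened and the five-membered ring is kept. The one new stereocentre, C4, is fixed by the stereospecific backside displacement on the (1R,5S)-epoxide, which should place the acetate cis to the C6 chain and trans to the retained C5 hydroxyl. The step needs attack at C4 and not at C5 or, in conjugate fashion, at C3: C4 is secondary and allylic, so developing positive charge is stabilised by the C2=C3 π bond, whereas C5 is fully substituted, crowded and flanked by the carbonyl, and acetic acid under acidic conditions is too weak a nucleophile for 1,4-addition. Because the nucleophile itself carries the acetyl group, the ester should end up on O4 alone, with O5 free and O6 still silylated; partial loss of the silyl ether would only anticipate step 12.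

Step 12
Reactants: 17 (1R,5R)-5-[(1S)-1-(tert-butyldimethylsilyloxy)pentadecyl]-5-hydroxy-4-oxocyclopent-2-en-1-yl acetate
Product: 18 (1R,5S)-5-hydroxy-5-[(1S)-1-hydroxypentadecyl]-4-oxocyclopent-2-en-1-yl acetate
Conditions: HF·pyridine, pyridine, THF, 0 °C to rt
Reagents that add atoms: none
Why: Fluoride-mediated cleavage of the silyl ether in a weakly acidic medium, which should spare the allylic acetate and the enone and avoids the base that could move the acetyl group from O4 to O6 or remove the C4 proton.

Compound list
1 | pentadecanoyl chloride | CCCCCCCCCCCCCCC(=O)Cl | starting material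
2 | bis(trimethylsilyl)acetylene | C[Si](C)(C)C#C[Si](C)(C)C | starting material
3 | 1-(trimethylsilyl)heptadec-1-yn-3-one | CCCCCCCCCCCCCCC(=O)C#C[Si](C)(C)C | intermediate
4 | (3S)-1-(trimethylsilyl)heptadec-1-yn-3-ol | CCCCCCCCCCCCCC[C@H](O)C#C[Si](C)(C)C | intermediate
5 | (3S)-heptadec-1-yn-3-ol | CCCCCCCCCCCCCC[C@H](O)C#C | intermediate
6 | tert-butyl{[(3S)-heptadec-1-yn-3-yl]oxy}dimethylsilane | CCCCCCCCCCCCCC[C@H](O[Si](C)(C)C(C)(C)C)C#C | intermediate
7 | ethylene | C=C | starting material
8 | hexacarbonyldicobalt complex of alkyne 6 (alkyne bridging the two cobalt atoms) | CCCCCCCCCCCCCC[C@H](O[Si](C)(C)C(C)(C)C)C12[Co]3(=C=O)(=C=O)(=C=O)[Co]1(=C=O)(=C=O)(=C=O)[CH]23 | intermediate (not isolated)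
9 | 2-[(1S)-1-(tert-butyldimethylsilyloxy)pentadecyl]cyclopent-2-en-1-one | CCCCCCCCCCCCCC[C@H](O[Si](C)(C)C(C)(C)C)C1=CCCC1=O | intermediate
10 | (1R)-2-[(1S)-1-(tert-butyldimethylsilyloxy)pentadecyl]cyclopent-2-en-1-ol | CCCCCCCCCCCCCC[C@H](O[Si](C)(C)C(C)(C)C)C1=CCC[C@H]1O | intermediate
11 | (1R,2R,5S)-1-[(1S)-1-(tert-butyldimethylsilyloxy)pentadecyl]-6-oxabicyclo[3.1.0]hexan-2-ol (epoxide cis to the ring hydroxyl) | CCCCCCCCCCCCCC[C@H](O[Si](C)(C)C(C)(C)C)[C@]12O[C@H]1CC[C@H]2O | intermediate
12 | (1R,5S)-1-[(1S)-1-(tert-butyldimethylsilyloxy)pentadecyl]-6-oxabicyclo[3.1.0]hexan-2-one | CCCCCCCCCCCCCC[C@H](O[Si](C)(C)C(C)(C)C)[C@]12O[C@H]1CCC2=O | intermediate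
13 | lithium enolate of 12 (enolate toward the ring CH2) | CCCCCCCCCCCCCC[C@H](O[Si](C)(C)C(C)(C)C)[C@]12O[C@H]1CC=C2[O-].[Li+] | intermediate (not isolated)
14 | tert-butyldimethyl{(1S)-1-[(1R,5S)-2-(trimethylsilyloxy)-6-oxabicyclo[3.1.0]hex-2-en-1-yl]pentadecyloxy}silane | CCCCCCCCCCCCCC[C@H](O[Si](C)(C)C(C)(C)C)[C@]12O[C@H]1CC=C2O[Si](C)(C)C | intermediate
15 | (1R,5S)-1-[(1S)-1-(tert-butyldimethylsilyloxy)pentadecyl]-6-oxabicyclo[3.1.0]hex-3-en-2-one (the 4,5-epoxycyclopent-2-enone, epoxide on the face of the future C5 hydroxyl) | CCCCCCCCCCCCCC[C@H](O[Si](C)(C)C(C)(C)C)[C@]12O[C@H]1C=CC2=O | intermediate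
16 | acetic acid | CC(=O)O | starting material
17 | (1R,5R)-5-[(1S)-1-(tert-butyldimethylsilyloxy)pentadecyl]-5-hydroxy-4-oxocyclopent-2-en-1-yl acetate (C6 silyl ether of the target) | CCCCCCCCCCCCCC[C@H](O[Si](C)(C)C(C)(C)C)[C@@]1(O)C(=O)C=C[C@H]1OC(C)=O | intermediate
18 | (1R,5S)-5-hydroxy-5-[(1S)-1-hydroxypentadecyl]-4-oxocyclopent-2-en-1-yl acetate | CCCCCCCCCCCCCC[C@H](O)[C@@]1(O)C(=O)C=C[C@H]1OC(C)=O | target

Total step count: 12. Longest linear sequence: 12 steps (1 to 18).

Steps most likely to fail

Step 11. The opening may be shared between C4 and C5, the Lewis acid may trigger rearrangement of the oxirane instead of capture by acetic acid, or early loss of the silyl group may be followed by acetylation at O6. The fallback sets out from 15 and separates the opening from the acylation. Dilute aqueous HClO4 in THF at 0 °C should hydrolyse the epoxide at C4 with the same inversion to give the trans-diol (4R,5R)-5-[(1S)-1-(tert-butyldimethylsilyloxy)pentadecyl]-4,5-dihydroxycyclopent-2-en-1-one F1. Ac2O in pyridine at 0 °C without an acyl-transfer catalyst should then esterify only the secondary allylic hydroxyl, the tertiary one being inert, and the route is rejoined at 17.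

Step 5. Uptake of gaseous ethylene may be slow, so that alkyne oligomerisation or reductive loss of the propargylic oxygen competes and conversion to the enone stays low. The fallback sets out from 1 and builds the same enone from a masked 2-metallated cyclopentenone. Acid chloride 1 with N,O-dimethylhydroxylamine hydrochloride and pyridine gives N-methoxy-N-methylpentadecanamide F2. Commercial 6-bromo-1,4-dioxaspiro[4.4]non-6-ene is lithiated with n-BuLi at −78 °C and acylated by F2 to give 1-(1,4-dioxaspiro[4.4]non-6-en-6-yl)pentadecan-1-one F3. Corey–Bakshi–Shibata reduction with the (R)-catalyst should give (1S)-1-(1,4-dioxaspiro[4.4]non-6-en-6-yl)pentadecan-1-ol F4. Silylation with TBSCl and imidazole gives tert-butyl{[(1S)-1-(1,4-dioxaspiro[4.4]non-6-en-6-yl)pentadecyl]oxy}dimethylsilane F5. Ketal hydrolysis with pyridinium p-toluenesulfonate in wet acetone comes back to the route at 9.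

Step 6. Hydride delivery may show poor facial selectivity if the C6 stereocentre opposes the catalyst, or hydroboration of the alkene may compete, so that step 7 would place the epoxide on the wrong face. The fallback sets out from 9 and reaches 12 directly by Weitz–Scheffer nucleophilic epoxidation (H2O2, NaOH, MeOH, 0 °C), leaving the face to the C6 silyloxy stereocentre. The diastereomeric epoxy ketones would be separated by chromatography and the (1R,5S)-isomer carried on at 12; no new compound is made.

Further compounds
F1 | step 11 | (4R,5R)-5-[(1S)-1-(tert-butyldimethylsilyloxy)pentadecyl]-4,5-dihydroxycyclopent-2-en-1-one | CCCCCCCCCCCCCC[C@H](O[Si](C)(C)C(C)(C)C)[C@@]1(O)C(=O)C=C[C@H]1O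
F2 | step 5 | N-methoxy-N-methylpentadecanamide | CCCCCCCCCCCCCCC(=O)N(C)OC
F3 | step 5 | 1-(1,4-dioxaspiro[4.4]non-6-en-6-yl)pentadecan-1-one | CCCCCCCCCCCCCCC(=O)C1=CCCC12OCCO2
F4 | step 5 | (1S)-1-(1,4-dioxaspiro[4.4]non-6-en-6-yl)pentadecan-1-ol | CCCCCCCCCCCCCC[C@H](O)C1=CCCC12OCCO2
F5 | step 5 | tert-butyl{[(1S)-1-(1,4-dioxaspiro[4.4]non-6-en-6-yl)pentadecyl]oxy}dimethylsilane | CCCCCCCCCCCCCC[C@H](O[Si](C)(C)C(C)(C)C)C1=CCCC12OCCO2
F0 | step 6 | none | none
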